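**Retrosynthetic overview**
1. Last step: the ten-membered ring and the γ-lactone close together. The C6–C7 bond is formed by an electrochemical, chromium-catalysed intramolecular γ-chloroallylation of the C7 aldehyde (sets C6–Cl, C7–O and the 5(16)-methylene); the C7 hydroxyl then lactonises onto the C19 ester.
2. C2–C3: zinc acetylide of an enyne dichloride adds to the ring A C2 aldehyde (then OAc); semihydrogenation gives the 3Z olefin.
3. C8–C9 and C8–C17: Ni/Cr coupling of the C9 aldehyde with 2-bromoacrolein acetal, ozonolysis, Mitsunobu inversion to the 9-acetate, Reformatsky addition of propanoate.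
4. Ring A from (S)-carvone (its C5 becomes C14): two C6 alkylations (C1), alkoxymethyl-lithium addition and oxidative 1,3-transposition (C9, C12=O), Criegee rearrangement (14-O), hydroxyl-directed hydrogenation (C10, C11).
5. Ring order: ring A (bought as carvone), then the ten-membered ring and the lactone in one final operation.

Convention: locants C1–C20 are the briarane numbering of the target (C15 = Me on C1, C16 = exocyclic CH2, C17/C18/C19 = lactone CH, its Me and C=O, C20 = Me on C11); α is the ring A face of the C14 oxygen, β the face of Me-15.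

**Step 1**
Reactants: 1 1,3-dichloropropan-2-one; 2 ethynylmagnesium bromide
Product: 3 1-chloro-2-(chloromethyl)but-3-yn-2-ol
Conditions: THF, −78 °C; aq. NH4Cl at −78 °C
Reagents that add atoms: none
Why: Grignard 1,2-addition to the activated ketone; the cold quench keeps the chlorohydrin alkoxide from closing to an epoxide.

**Step 2**
Reactants: 3 1-chloro-2-(chloromethyl)but-3-yn-2-ol
Product: 5 (E)-1-chloro-2-(chloromethyl)but-1-en-3-yne, via sulfamate ester 4 (not isolated)
Conditions: methyl N-(triethylammoniosulfonyl)carbamate (Burgess reagent), benzene, 25 → 55 °C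
Reagents that add atoms: none
Why: Burgess dehydration (syn Ei elimination); only the CH2Cl hydrogens are β, and chlorine ends cis to the slim ethynyl group (E major, Z removed by distillation).

**Step 3**
Reactants: 6 3,3-diethoxyprop-1-ene
Product: 8 2-bromo-3,3-diethoxyprop-1-ene, via 2,3-dibromo-1,1-diethoxypropane 7 (not isolated)
Conditions: Br2, CH2Cl2, −20 °C; then KOtBu, THF, 0 °C
Reagents that add atoms: bromine BrBr
Why: alkene bromination, then E2 loss of HBr through the acidified C2–H (known preparation of 2-bromoacrolein acetals).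

**Step 4**
Reactants: 9 (S)-(+)-carvone; 10 benzyl chloromethyl ether
Product: 12 (5S,6S)-6-[(benzyloxy)methyl]-2-methyl-5-(prop-1-en-2-yl)cyclohex-2-en-1-one, via lithium enolate 11 (not isolated)
Conditions: LiN(iPr)2, THF, −78 °C; then 10, −78 → −30 °C
Reagents that add atoms: none
Why: kinetic deprotonation at C6 and enolate C-alkylation anti to the isopropenyl group; this C6 configuration is erased in step 5.

**Step 5**
Reactants: 12 (5S,6S)-6-[(benzyloxy)methyl]-2-methyl-5-(prop-1-en-2-yl)cyclohex-2-en-1-one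
Product: 14 (5R,6R)-6-[(benzyloxy)methyl]-2,6-dimethyl-5-(prop-1-en-2-yl)cyclohex-2-en-1-one, via lithium enolate 13 (not isolated)
Conditions: LiN(iPr)2, THF, −78 °C; then MeI, DMPU, −78 → −40 °C
Reagents that add atoms: iodomethane CI
Why: second enolate alkylation; MeI enters anti to the C5 isopropenyl group, so the quaternary carbon (future C1) carries Me-15 trans and CH2OBn (future C2) cis to the future C14 oxygen.

**Step 6**
Reactants: 14 (5R,6R)-6-[(benzyloxy)methyl]-2,6-dimethyl-5-(prop-1-en-2-yl)cyclohex-2-en-1-one; 15 tributyl[(methoxymethoxy)methyl]stannane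
Product: 16 (5R,6R)-6-[(benzyloxy)methyl]-1-[(methoxymethoxy)methyl]-2,6-dimethyl-5-(prop-1-en-2-yl)cyclohex-2-en-1-ol (both C1 epimers)
Conditions: n-BuLi, THF, −78 °C (tin–lithium exchange on 15); then 14, −78 °C; H2O
Reagents that add atoms: none
Why: Still-type α-alkoxymethyl-lithium 1,2-addition to the enone carbonyl brings in C9; the carbinol configuration is irrelevant because this carbon becomes sp2 in step 7.

**Step 7**
Reactants: 16 tertiary allylic alcohol
Product: 17 (4S,5R)-4-[(benzyloxy)methyl]-3-[(methoxymethoxy)methyl]-2,4-dimethyl-5-(prop-1-en-2-yl)cyclohex-2-en-1-one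
Conditions: pyridinium chlorochromate [C5H5NH][CrO3Cl], NaOAc, 4 Å sieves, CH2Cl2, 23 °C
Reagents that add atoms: pyridinium chlorochromate [O-][Cr](=O)(=O)Cl.c1cc[nH+]cc1
Why: Dauben–Babler oxidative 1,3-transposition; [3,3] shift of the tertiary allylic chromate ester and oxidation give the C12 enone with C9 on C10.

**Step 8**
Reactants: 17 transposed enone
Product: 19 (4S,5S)-5-acetoxy-4-[(benzyloxy)methyl]-3-[(methoxymethoxy)methyl]-2,4-dimethylcyclohex-2-en-1-one, via methoxy hydroperoxide 18 (not isolated)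
Conditions: O3, CH2Cl2/MeOH, −78 °C; then Ac2O, pyridine, DMAP (cat.), 0 → 40 °C
Reagents that add atoms: ozone [O-][O+]=O; methanol CO
Why: ozone cleaves only the electron-rich isopropenyl group (the enone C=C is deactivated); Criegee rearrangement of the acetylated hydroperoxide migrates the ring carbon with retention and gives the 14α-acetate.

**Step 9**
Reactants: 19 acetate enone
Product: 20 (4S,5S)-4-[(benzyloxy)methyl]-5-hydroxy-3-(hydroxymethyl)-2,4-dimethylcyclohex-2-en-1-one
Conditions: HCl (1 M, from AcCl) in MeOH, 40 °C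
Reagents that add atoms: none
Why: acid-catalysed methanolysis removes the methoxymethyl acetal and the acetate (transacetalisation, transesterification); no stereocenter is touched.

**Step 10**
Reactants: 20 enone diol
Product: 21 (2R,3S,4S,5S)-4-[(benzyloxy)methyl]-5-hydroxy-3-(hydroxymethyl)-2,4-dimethylcyclohexan-1-one
Conditions: H2 (30 bar), [Ir(cod)(PCy3)(py)]PF6 (10 mol %), CH2Cl2, 23 °C
Reagents that add atoms: none
Why: hydroxyl-directed hydrogenation; iridium held by the 14α-OH adds both hydrogens syn to the α face of C10=C11, which sets H-10α and H-11α (C9 and Me-20 β) together.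

**Step 11**
Reactants: 21 saturated keto diol
Product: 22 (1S,2S,3S,6R)-2-[(benzyloxy)methyl]-3-hydroxy-2,6-dimethyl-5-oxocyclohexane-1-carbaldehyde
Conditions: TEMPO (10 mol %), PhI(OAc)2, CH2Cl2, 23 °C
Reagents that add atoms: none
Why: oxoammonium (TEMPO) oxidation is selective for the primary alcohol over the secondary C14-OH and stops at the aldehyde.

**Step 12**
Reactants: 22 hydroxy aldehyde
Product: 23 (1S,2S,3S,4R)-2-[(benzyloxy)methyl]-3-formyl-2,4-dimethyl-5-oxocyclohexyl butanoate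
Conditions: butyric anhydride, pyridine, DMAP (cat.), CH2Cl2, 0 °C
Reagents that add atoms: butyric anhydride CCCC(=O)OC(=O)CCC
Why: DMAP-catalysed acylation of the only free hydroxyl installs the C14 butyrate.

**Step 13**
Reactants: 23 ring A aldehyde; 8 2-bromo-3,3-diethoxyprop-1-ene
Product: 24 (9R)-allylic alcohol (23 with CHO replaced by CH(OH)–C(=CH2)–CH(OEt)2)
Conditions: CrCl2 (4 equiv), NiCl2 (2 mol %), DMF, 23 °C; aq. work-up
Reagents that add atoms: none
Why: Nozaki–Hiyama–Kishi alkenylation adds only to the aldehyde (ketone and esters survive); Felkin–Anh attack anti to the quaternary C1 gives the 9R carbinol, the epimer wanted for the inversion in step 15.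

**Step 14**
Reactants: 24 (9R)-allylic alcohol
Product: 26 (9R)-α-hydroxy ketone (side chain CH(OH)–C(=O)–CH(OEt)2), via ozonide 25 (not isolated)
Conditions: O3, CH2Cl2, −78 °C; then Me2S, −78 → 23 °C
Reagents that add atoms: ozone [O-][O+]=O
Why: ozonolysis with reductive work-up turns the only olefin into the C8 ketone.

**Step 15**
Reactants: 26 (9R)-α-hydroxy ketone
Product: 27 (9S)-α-acetoxy ketone (side chain CH(OAc)–C(=O)–CH(OEt)2)
Conditions: PPh3, diisopropyl azodicarboxylate, AcOH, toluene, 0 → 23 °C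
Reagents that add atoms: acetic acid CC(=O)O
Why: Mitsunobu reaction; SN2 displacement by acetate at the α-keto carbinol carbon (activated for SN2) inverts C9 and gives the 9S acetate.

**Step 16**
Reactants: 27 (9S)-α-acetoxy ketone; 28 methyl 2-bromopropanoate (racemic)
Product: 29 Reformatsky adduct (side chain (9S)-CH(OAc)–(8R)-C(OH)[CH(OEt)2]–(17R)-CH(CH3)CO2CH3)
Conditions: Zn dust (activated with cat. Me3SiCl), THF, 0 → 23 °C; aq. NH4Cl
Reagents that add atoms: none
Why: Reformatsky reaction; the zinc enolate attacks the most electrophilic ketone (flanked by OAc and acetal) and leaves the hindered C12 ketone. Polar Felkin–Anh attack anti to the poorly chelating C9–OAc bond gives 8R, and a chair transition state with the C9 branch equatorial gives 17R (minor C17 epimer removed by chromatography).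

**Step 17**
Reactants: 29 Reformatsky adduct
Product: 30 primary alcohol (29 with CH2OBn turned into CH2OH at C2)
Conditions: H2 (1 atm), Pd(OH)2/C, EtOAc, 23 °C
Reagents that add atoms: none
Why: hydrogenolysis of the benzyl ether; no olefin is present at this stage.

**Step 18**
Reactants: 30 primary alcohol
Product: 31 C2 aldehyde
Conditions: Dess–Martin periodinane, NaHCO3, CH2Cl2, 23 °C
Reagents that add atoms: none
Why: Dess–Martin oxidation of the neopentyl primary alcohol to the non-enolisable aldehyde; the tertiary C8-OH cannot be oxidised.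

**Step 19**
Reactants: 31 C2 aldehyde; 5 (E)-1-chloro-2-(chloromethyl)but-1-en-3-yne
Product: 33 (2S)-propargylic acetate carrying C2(OAc)–C≡C–C(CH2Cl)=CHCl, via zinc alkoxide 32 (not isolated)
Conditions: Zn(OTf)2, iPr2NEt, toluene, 23 °C; then Ac2O, DMAP (cat.), 0 °C
Reagents that add atoms: acetic anhydride CC(=O)OC(C)=O
Why: zinc acetylide addition to an aldehyde (Carreira conditions without chiral ligand); Felkin–Anh attack anti to the large C10 branch on the quaternary C1 gives 2S, and the zinc alkoxide is acetylated in the same flask.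

**Step 20**
Reactants: 33 (2S)-propargylic acetate
Product: 34 (3Z)-diene (C2(OAc)–CH=CH–C(CH2Cl)=CHCl)
Conditions: H2 (1 atm), Pd/CaCO3 poisoned with Pb(OAc)2, quinoline, EtOAc, 0 °C
Reagents that add atoms: none
Why: Lindlar-type semihydrogenation; syn addition of H2 to the alkyne gives the 3Z olefin, and the vinyl and allyl chlorides survive the poisoned catalyst.

**Step 21**
Reactants: 34 (3Z)-diene acetal
Product: 36 seco aldehyde (C7 CHO; 8-OSiEt3), via collidinium salt 35 (not isolated)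
Conditions: Et3SiOTf (3 equiv), 2,4,6-collidine, CH2Cl2, 0 °C; then H2O
Reagents that add atoms: triethylsilyl trifluoromethanesulfonate CC[Si](CC)(CC)OS(=O)(=O)C(F)(F)F; water O
Why: silyl triflate–collidine acetal cleavage (Fujioka type); the acetal becomes a collidinium salt that water hydrolyses to the aldehyde without acid, and the tertiary C8-OH is silylated at the same time. The allylic acetate and the chlorides are not ionised.

**Step 22**
Reactants: 36 seco aldehyde
Product: 39 ptilosarcone, via macrocyclic bis-silyl ether 37 (not isolated), via macrocyclic diol ester 38 (not isolated)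
Conditions: CrCl3(thf)3 (15 mol %), Me3SiCl (3 equiv), Bu4NPF6 (0.1 M), DMF, undivided cell, Al anode, reticulated vitreous carbon cathode, −1.1 V vs Ag/AgCl, 0 °C, 36 added over 10 h (final 2 mM), 2.1 F/mol; then HF·pyridine, THF, 0 → 23 °C
Reagents that add atoms: none
Why: Proposed new method: the cathode regenerates divalent chromium from CrCl3, and two equivalents of it reduce the primary allylic C–Cl bond of 36 (not the vinylic one) to a γ-chloroallyl species of trivalent chromium σ-bound at C16; this adds through a six-membered chair transition state by its chlorine-bearing γ-carbon (C6) to the C7 aldehyde (Nozaki–Hiyama-type allylation), which forms C6–C7 and the ten-membered ring, turns C16 into the exocyclic methylene, puts the chlorine of the E-vinyl chloride equatorial (6,7-anti, 6S) and attacks the aldehyde face anti to the non-chelating C8–OSiEt3 bond (polar Felkin–Anh, 7R); Me3SiCl frees chromium from the alkoxide, and HF·pyridine removes both silyl groups so that the C7 hydroxyl lactonises onto the C19 ester. The closest known reactions are the chromium-electrocatalytic Nozaki–Hiyama–Kishi coupling of alkenyl halides, stoichiometric chromium allylation macrocyclisations to ten-membered carbocycles, and γ-chloroallyl-boron or -indium additions that give chlorohydrins; a catalytic electrochemical γ-chloroallyl-chromium addition, and its use for ring closure, has not been shown.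

**Compound list**
1 | 1,3-dichloropropan-2-one | ClCC(=O)CCl | starting material
2 | ethynylmagnesium bromide | C#C[Mg]Br | starting material
3 | 1-chloro-2-(chloromethyl)but-3-yn-2-ol | ClCC(O)(CCl)C#C | intermediate
4 | triethylammonium N-(methoxycarbonyl)sulfamate ester of 3 | CC[NH+](CC)CC.COC(=O)[N-]S(=O)(=O)OC(CCl)(CCl)C#C | intermediate
5 | (E)-1-chloro-2-(chloromethyl)but-1-en-3-yne (vinylic Cl cis to ethynyl) | ClC/C(C#C)=C/Cl | intermediate
6 | 3,3-diethoxyprop-1-ene (acrolein diethyl acetal) | C=CC(OCC)OCC | starting material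
7 | 2,3-dibromo-1,1-diethoxypropane | BrCC(Br)C(OCC)OCC | intermediate
8 | 2-bromo-3,3-diethoxyprop-1-ene | C=C(Br)C(OCC)OCC | intermediate
9 | (S)-(+)-carvone | CC(=C)[C@H]1CC=C(C)C(=O)C1 | starting material
10 | benzyl chloromethyl ether | ClCOCc1ccccc1 | starting material
11 | lithium enolate of 9 (O–C1=C6) | [Li]OC1=C[C@@H](C(C)=C)CC=C1C | intermediate
12 | (5S,6S)-6-[(benzyloxy)methyl]-2-methyl-5-(prop-1-en-2-yl)cyclohex-2-en-1-one | c1ccc(COC[C@H]2C(=O)C(C)=CC[C@@H]2C(C)=C)cc1 | intermediate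
13 | lithium enolate of 12 (O–C1=C6) | [Li]OC1=C(COCc2ccccc2)[C@@H](C(C)=C)CC=C1C | intermediate
14 | (5R,6R)-6-[(benzyloxy)methyl]-2,6-dimethyl-5-(prop-1-en-2-yl)cyclohex-2-en-1-one (6-Me trans, 6-CH2OBn cis to isopropenyl) | c1ccc(COC[C@]2(C)C(=O)C(C)=CC[C@@H]2C(C)=C)cc1 | intermediate
15 | tributyl[(methoxymethoxy)methyl]stannane | CCCC[Sn](CCCC)(CCCC)COCOC | starting material
16 | (5R,6R)-6-[(benzyloxy)methyl]-1-[(methoxymethoxy)methyl]-2,6-dimethyl-5-(prop-1-en-2-yl)cyclohex-2-en-1-ol (both C1 epimers) | c1ccc(COC[C@]2(C)C(O)(COCOC)C(C)=CC[C@@H]2C(C)=C)cc1 | intermediate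
17 | (4S,5R)-4-[(benzyloxy)methyl]-3-[(methoxymethoxy)methyl]-2,4-dimethyl-5-(prop-1-en-2-yl)cyclohex-2-en-1-one | c1ccc(COC[C@]2(C)C(COCOC)=C(C)C(=O)C[C@@H]2C(C)=C)cc1 | intermediate
18 | 17 with the isopropenyl group turned into C(CH3)(OCH3)OOH | c1ccc(COC[C@]2(C)C(COCOC)=C(C)C(=O)C[C@@H]2C(C)(OC)OO)cc1 | intermediate
19 | (4S,5S)-5-acetoxy-4-[(benzyloxy)methyl]-3-[(methoxymethoxy)methyl]-2,4-dimethylcyclohex-2-en-1-one | c1ccc(COC[C@]2(C)C(COCOC)=C(C)C(=O)C[C@@H]2OC(C)=O)cc1 | intermediate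
20 | (4S,5S)-4-[(benzyloxy)methyl]-5-hydroxy-3-(hydroxymethyl)-2,4-dimethylcyclohex-2-en-1-one | c1ccc(COC[C@]2(C)C(CO)=C(C)C(=O)C[C@@H]2O)cc1 | intermediate
21 | (2R,3S,4S,5S)-4-[(benzyloxy)methyl]-5-hydroxy-3-(hydroxymethyl)-2,4-dimethylcyclohexan-1-one (Me-15 β; CH2OBn, H-10, H-11, 14-OH α) | c1ccc(COC[C@]2(C)[C@H]([C@@H](C)C(=O)C[C@@H]2O)CO)cc1 | intermediate
22 | (1S,2S,3S,6R)-2-[(benzyloxy)methyl]-3-hydroxy-2,6-dimethyl-5-oxocyclohexane-1-carbaldehyde | c1ccc(COC[C@]2(C)[C@H]([C@@H](C)C(=O)C[C@@H]2O)C=O)cc1 | intermediate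
23 | (1S,2S,3S,4R)-2-[(benzyloxy)methyl]-3-formyl-2,4-dimethyl-5-oxocyclohexyl butanoate | c1ccc(COC[C@]2(C)[C@H]([C@@H](C)C(=O)C[C@@H]2OC(=O)CCC)C=O)cc1 | intermediate
24 | 23 with CHO replaced by (9R)-CH(OH)–C(=CH2)–CH(OEt)2 | c1ccc(COC[C@]2(C)[C@H]([C@@H](C)C(=O)C[C@@H]2OC(=O)CCC)[C@@H](O)C(=C)C(OCC)OCC)cc1 | intermediate
25 | 1,2,4-trioxolane (ozonide) of the C8 methylene of 24 | c1ccc(COC[C@]2(C)[C@H]([C@@H](C)C(=O)C[C@@H]2OC(=O)CCC)[C@@H](O)C3(C(OCC)OCC)OCOO3)cc1 | intermediate
26 | 23 with CHO replaced by (9R)-CH(OH)–C(=O)–CH(OEt)2 | c1ccc(COC[C@]2(C)[C@H]([C@@H](C)C(=O)C[C@@H]2OC(=O)CCC)[C@@H](O)C(=O)C(OCC)OCC)cc1 | intermediate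
27 | 23 with CHO replaced by (9S)-CH(OAc)–C(=O)–CH(OEt)2 | c1ccc(COC[C@]2(C)[C@H]([C@@H](C)C(=O)C[C@@H]2OC(=O)CCC)[C@H](OC(C)=O)C(=O)C(OCC)OCC)cc1 | intermediate
28 | methyl 2-bromopropanoate (racemic) | COC(=O)C(C)Br | starting material
29 | 23 with CHO replaced by (9S)-CH(OAc)–(8R)-C(OH)[CH(OEt)2]–(17R)-CH(CH3)CO2CH3 | c1ccc(COC[C@]2(C)[C@H]([C@@H](C)C(=O)C[C@@H]2OC(=O)CCC)[C@H](OC(C)=O)[C@](C(OCC)OCC)(O)[C@@H](C)C(=O)OC)cc1 | intermediate
30 | 29 with CH2OBn turned into CH2OH (C2 alcohol) | OC[C@]1(C)[C@H]([C@@H](C)C(=O)C[C@@H]1OC(=O)CCC)[C@H](OC(C)=O)[C@](C(OCC)OCC)(O)[C@@H](C)C(=O)OC | intermediate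
31 | 29 with CH2OBn turned into CHO (C2 aldehyde) | O=C[C@]1(C)[C@H]([C@@H](C)C(=O)C[C@@H]1OC(=O)CCC)[C@H](OC(C)=O)[C@](C(OCC)OCC)(O)[C@@H](C)C(=O)OC | intermediate
32 | zinc triflate alkoxide of the (2S)-propargylic alcohol from 31 and 5 | Cl/C=C(CCl)\C#C[C@H](O[Zn]OS(=O)(=O)C(F)(F)F)[C@]1(C)[C@H]([C@@H](C)C(=O)C[C@@H]1OC(=O)CCC)[C@H](OC(C)=O)[C@](C(OCC)OCC)(O)[C@@H](C)C(=O)OC | intermediate
33 | (2S)-propargylic acetate, C2(OAc)–C≡C–C(CH2Cl)=CHCl (E), rest as 29 | Cl/C=C(CCl)\C#C[C@H](OC(C)=O)[C@]1(C)[C@H]([C@@H](C)C(=O)C[C@@H]1OC(=O)CCC)[C@H](OC(C)=O)[C@](C(OCC)OCC)(O)[C@@H](C)C(=O)OC | intermediate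
34 | (3Z)-alkene from 33, C2(OAc)–CH=CH–C(CH2Cl)=CHCl | Cl/C=C(CCl)\C=C/[C@H](OC(C)=O)[C@]1(C)[C@H]([C@@H](C)C(=O)C[C@@H]1OC(=O)CCC)[C@H](OC(C)=O)[C@](C(OCC)OCC)(O)[C@@H](C)C(=O)OC | intermediate
35 | 34 with CH(OEt)2 turned into CH(OEt)(2,4,6-trimethylpyridinium) triflate and 8-OH into OSiEt3 | Cl/C=C(CCl)\C=C/[C@H](OC(C)=O)[C@]1(C)[C@H]([C@@H](C)C(=O)C[C@@H]1OC(=O)CCC)[C@H](OC(C)=O)[C@](C(OCC)[n+]2c(C)cc(C)cc2C)(O[Si](CC)(CC)CC)[C@@H](C)C(=O)OC.[O-]S(=O)(=O)C(F)(F)F | intermediate
36 | seco aldehyde: 34 with CH(OEt)2 turned into CHO (C7) and 8-OH into OSiEt3 | Cl/C=C(CCl)\C=C/[C@H](OC(C)=O)[C@]1(C)[C@H]([C@@H](C)C(=O)C[C@@H]1OC(=O)CCC)[C@H](OC(C)=O)[C@](C=O)(O[Si](CC)(CC)CC)[C@@H](C)C(=O)OC | intermediate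
37 | ptilosarcone with the lactone open: 7-OSiMe3, 8-OSiEt3, C19 methyl ester (6S,7R) | C=C1/C=C\[C@H](OC(C)=O)[C@]2(C)[C@H]([C@@H](C)C(=O)C[C@@H]2OC(=O)CCC)[C@H](OC(C)=O)[C@](O[Si](CC)(CC)CC)([C@@H](C)C(=O)OC)[C@@H](O[Si](C)(C)C)[C@H]1Cl | intermediate
38 | as 37 with free 7-OH and 8-OH | C=C1/C=C\[C@H](OC(C)=O)[C@]2(C)[C@H]([C@@H](C)C(=O)C[C@@H]2OC(=O)CCC)[C@H](OC(C)=O)[C@](O)([C@@H](C)C(=O)OC)[C@@H](O)[C@H]1Cl | intermediate
39 | ptilosarcone | C=C1/C=C\[C@H](OC(C)=O)[C@]2(C)[C@H]([C@@H](C)C(=O)C[C@@H]2OC(=O)CCC)[C@H](OC(C)=O)[C@]2(O)[C@@H](C)C(=O)O[C@H]2[C@H]1Cl | target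

**Step count and risks**
Total: 22 steps. Longest linear sequence: 19 steps (steps 4–22, from (S)-carvone).

Three steps most likely to fail:

1. Step 22 (the proposed new electrochemical γ-chloroallylation ring closure). Risks: over-reduction of the product's allylic chloride, ring strain, and C6/C7 facial control. Fallback with known chemistry, setting out from 31 and coming back at 39: 31 is alkynylated and acetylated as in step 19 with the literature reagent (E)-1-iodo-2-methylbut-1-en-3-yne F1 to give the propargylic acetate F2. Semihydrogenation as in step 20 gives the (3Z,5E)-iodo-diene F3, and Et3SiOTf/collidine then water as in step 21 gives the 8-OSiEt3 aldehyde F4. A stoichiometric NiCl2/CrCl2 Nozaki–Hiyama–Kishi macrocyclisation at high dilution (F4 holds no allylic halide), followed by HF·pyridine, gives the 16-methyl (3Z,5E)-diene lactone F5. An ene-type allylic chlorination of its trisubstituted 5,6-olefin (N-chlorosuccinimide, cat. PhSeCl, CH2Cl2) moves the double bond to C5=C16 and places chlorine at C6, giving 39.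

2. Step 10 (directed hydrogenation of a tetrasubstituted, electron-poor enone). Fallback setting out from 19 and coming back at 21: NaBH4/CeCl3 (MeOH, −40 °C) reduces the C12 ketone of 19, hydride entering anti to the 14α-acetate, to the 12α-allylic alcohol F6. The now electron-rich olefin is hydrogenated with [Ir(cod)(PCy3)(py)]PF6 under allylic-hydroxyl direction to the saturated alcohol F7. Dess–Martin oxidation returns the ketone as the keto acetate F8, and HCl/MeOH as in step 9 gives 21.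

3. Step 15 (Mitsunobu inversion at a hindered α-keto carbinol). Fallback setting out from 24 and coming back at 27: Dess–Martin oxidation of 24 gives the cross-conjugated enone F9. Felkin–Anh 1,2-reduction (NaBH4/CeCl3, −78 °C; hydride now takes the trajectory that carbon took in step 13) gives the 9S allylic alcohol F10. Acetylation (Ac2O, pyridine) gives the allylic acetate F11, and ozonolysis (O3; Me2S) gives 27.

**Further compounds**
F1 | step 22 | (E)-1-iodo-2-methylbut-1-en-3-yne | I/C=C(C)/C#C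
F2 | step 22 | (2S)-propargylic acetate from 31 and F1, C2(OAc)–C≡C–C(CH3)=CHI | I/C=C(C)/C#C[C@H](OC(C)=O)[C@]1(C)[C@H]([C@@H](C)C(=O)C[C@@H]1OC(=O)CCC)[C@H](OC(C)=O)[C@](C(OCC)OCC)(O)[C@@H](C)C(=O)OC
F3 | step 22 | (3Z,5E)-iodo-diene acetal | I/C=C(C)/C=C\[C@H](OC(C)=O)[C@]1(C)[C@H]([C@@H](C)C(=O)C[C@@H]1OC(=O)CCC)[C@H](OC(C)=O)[C@](C(OCC)OCC)(O)[C@@H](C)C(=O)OC
F4 | step 22 | (3Z,5E)-iodo-diene C7 aldehyde with 8-OSiEt3 | I/C=C(C)/C=C\[C@H](OC(C)=O)[C@]1(C)[C@H]([C@@H](C)C(=O)C[C@@H]1OC(=O)CCC)[C@H](OC(C)=O)[C@](C=O)(O[Si](CC)(CC)CC)[C@@H](C)C(=O)OC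
F5 | step 22 | 6-dechloro-16-methyl (3Z,5E)-diene lactone (ptilosarcone skeleton with C5(CH3)=C6) | C/C=1/C=C\[C@H](OC(C)=O)[C@]2(C)[C@H]([C@@H](C)C(=O)C[C@@H]2OC(=O)CCC)[C@H](OC(C)=O)[C@]2(O)[C@@H](C)C(=O)O[C@H]2/C=1
F6 | step 10 | 12α-allylic alcohol from 19 (C12-OH cis to 14-OAc) | c1ccc(COC[C@]2(C)C(COCOC)=C(C)[C@H](O)C[C@@H]2OC(C)=O)cc1
F7 | step 10 | saturated 12α-alcohol (H-10α, H-11α; 9-OMOM, 14-OAc) | c1ccc(COC[C@]2(C)[C@H]([C@@H](C)[C@H](O)C[C@@H]2OC(C)=O)COCOC)cc1
F8 | step 10 | saturated C12 ketone with 9-OMOM and 14-OAc | c1ccc(COC[C@]2(C)[C@H]([C@@H](C)C(=O)C[C@@H]2OC(C)=O)COCOC)cc1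
F9 | step 15 | C9 enone, side chain C(=O)–C(=CH2)–CH(OEt)2 | c1ccc(COC[C@]2(C)[C@H]([C@@H](C)C(=O)C[C@@H]2OC(=O)CCC)C(=O)C(=C)C(OCC)OCC)cc1
F10 | step 15 | (9S)-allylic alcohol, side chain CH(OH)–C(=CH2)–CH(OEt)2 | c1ccc(COC[C@]2(C)[C@H]([C@@H](C)C(=O)C[C@@H]2OC(=O)CCC)[C@H](O)C(=C)C(OCC)OCC)cc1
F11 | step 15 | (9S)-allylic acetate, side chain CH(OAc)–C(=CH2)–CH(OEt)2 | c1ccc(COC[C@]2(C)[C@H]([C@@H](C)C(=O)C[C@@H]2OC(=O)CCC)[C@H](OC(C)=O)C(=C)C(OCC)OCC)cc1
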